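The ten-membered ring is treated as the perimeter of a cis-decalin: ring A (C3–C8) comes from carvone, ring B (C8, C9, C10, C1, C2, C3) is annulated onto it, and the shared C3–C8 bond is then cut. The feature exploited is that the acyloxy carbons C3 and C8 face each other 1,6 across the macrocycle while C4=C5 lies inside ring A. One glycol scission opens the ring, creates both carbonyls that become the ester carbinols and leaves C4=C5 Z. The precursor 22 is a cis-fused C3,C8-diol whose O1, O3, O6, O8 and O10 all sit on the face opposite the C7 side chain, with O1/O10 tied as an acetonide.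

Key step: step 13

Convention: germacrane numbers are used from step 1 on (carvone C1–C6 = C3, C4, C5, C6, C7, C8; side chain C11, C12 = oxygenated carbon, C13 = methylene). β is the face that carries the C7 side chain when the ring is drawn flat, α is the opposite face.

Remark on the chemistry: all reagents reach ring A anti to the C7 side chain. Every ring oxygen of 22 is therefore brought in as an electrophile (oxaziridine, singlet oxygen, OsO4). C2 is attached to an sp2 C3. As a result C2 and C9 are both β and the ring fusion is cis.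

Step 1
Reactants: 1 (S)-carvone
Product: 2 (S)-10-chlorocarvone (C12 chloride)
Conditions: Ca(OCl)2, solid CO2, CH2Cl2–H2O, 0 °C
Reagents that add atoms: calcium hypochlorite, [Ca+2].[O-]Cl.[O-]Cl
Why: Ene-type allylic chlorination by HOCl made in the flask picks the only electron-rich alkene (the enone C4=C5 is deactivated), puts a leaving group on the future C12 and leaves C7 untouched, so that no late allylic oxidation has to choose between alkenes.

Step 2
Reactants: 2 (S)-10-chlorocarvone
Product: 4 (S)-10-hydroxycarvone (C12 alcohol), via allylic acetate 3 (not isolated)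
Conditions: KOAc, DMF, 50 °C; then MeOH, K2CO3 (cat.), rt
Reagents that add atoms: potassium acetate, CC(=O)[O-].[K+]
Why: SN2 displacement of the primary allylic chloride by acetate and carbonate-catalysed transesterification of 3 in the same flask are routine and touch no stereocentre.

Step 3
Reactants: 4 (S)-10-hydroxycarvone
Product: 5 C12 TBDPS ether of 4
Conditions: TBDPSCl, imidazole, DMF, rt
Reagents that add atoms: tert-butylchlorodiphenylsilane, CC(C)(C)[Si](Cl)(c1ccccc1)c1ccccc1
Why: Standard silylation of a primary alcohol; the bulky, acid-stable TBDPS group later shields and deactivates C11=C13 towards OsO4 and outlives the acetonide.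

Step 4
Reactants: 5 C12 TBDPS ether; 6 3-bromo-2-methylpropene
Product: 8 8α-methallyl enone (methallyl trans to the C7 side chain), via lithium enolate 7 (not isolated)
Conditions: LDA, THF, −78 °C; then 6, −78 to −20 °C
Reagents that add atoms: 3-bromo-2-methylpropene (6), C=C(C)CBr
Why: Kinetic α′-deprotonation gives the cross-conjugated enolate 7 and its SN2 alkylation by the allylic bromide forms C8–C9 anti to the C7 side chain (enolate alkylation); this C8 configuration is provisional because C8 is planarised again in step 5.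

Step 5
Reactants: 8 8α-methallyl enone
Product: 11 8α-trimethylsilyloxy-8β-methallyl enone, via lithium enolate 9 (not isolated), via lithium alkoxide 10 (not isolated)
Conditions: LDA, THF, −78 °C; 2-(phenylsulfonyl)-3-phenyloxaziridine, −78 °C; then TMSCl, −78 to 0 °C
Reagents that add atoms: 2-(phenylsulfonyl)-3-phenyloxaziridine, O=S(=O)(N1OC1c1ccccc1)c1ccccc1; chlorotrimethylsilane, C[Si](C)(C)Cl
Why: Electrophilic hydroxylation of the tetrasubstituted enolate 9 by the N-sulfonyloxaziridine takes place on the α face, anti to the pseudoaxial C7 side chain, which sets O8 α and C9 β, and silylation of alkoxide 10 in the same flask protects it for the next deprotonation.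

Step 6
Reactants: 11 8α-trimethylsilyloxy-8β-methallyl enone
Product: 13 dienyl triflate (C3–OTf, C3=C4, C5=C6), via potassium dienolate 12 (not isolated)
Conditions: KHMDS, THF, −78 °C; then PhNTf2, −78 to 0 °C
Reagents that add atoms: N-phenylbis(trifluoromethanesulfonimide), O=S(=O)(N(c1ccccc1)S(=O)(=O)C(F)(F)F)C(F)(F)F
Why: With C8 quaternary the only acidic hydrogens are those at C6, so γ-deprotonation gives the linear dienolate 12 and O-sulfonylation gives the 1,3-dienyl triflate (enol triflate formation), C7 and C8 being untouched.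

Step 7
Reactants: 13 dienyl triflate; 14 allyltributylstannane
Product: 15 3-allyl cyclohexa-1,3-diene (C3=C4, C5=C6)
Conditions: Pd(PPh3)4 (cat.), LiCl, THF, 65 °C
Reagents that add atoms: allyltributylstannane (14), C=CC[Sn](CCCC)(CCCC)CCCC
Why: Stille coupling through zerovalent palladium joins C2 to an sp2 C3, a coupling known for equally hindered 2,6,6-trisubstituted cyclohexenyl triflates; it replaces 1,2-addition to the ketone, in which the carbon nucleophile would enter from the α face and give a trans-diol that cannot be closed to an unstrained decalin.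

Step 8
Reactants: 15 3-allyl cyclohexa-1,3-diene
Product: 18 3α,6α,8α-triol with C4=C5, via endoperoxide 16 (not isolated), via silyl ether diol 17 (not isolated)
Conditions: O2, tetraphenylporphyrin (cat.), visible light, CH2Cl2, −20 °C; then thiourea, MeOH–H2O, 0 °C to rt; then K2CO3 (cat.), rt
Reagents that add atoms: dioxygen, O=O
Why: [4+2] cycloaddition of singlet oxygen to the s-cis diene C3=C4–C5=C6 occurs on the α face (only H7 and O8 lie there, C9 and the C7 side chain block the β face), so one event sets O3 and O6 α and moves the alkene to C4=C5; thiourea then cleaves only the O–O bond and carbonate-catalysed methanolysis removes the trimethylsilyl group.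

Step 9
Reactants: 18 3α,6α,8α-triol
Product: 19 6-O-TBS ether of 18
Conditions: TBSCl, imidazole, DMF, rt
Reagents that add atoms: tert-butylchlorodimethylsilane, CC(C)(C)[Si](C)(C)Cl
Why: Silylation selects the only secondary hydroxyl, the two tertiary carbinols at C3 and C8 being inert to TBSCl.

Step 10
Reactants: 19 6-O-TBS ether
Product: 20 cis-decalin 3α,8α-diol with C1=C10 and C4=C5
Conditions: second-generation Grubbs catalyst RuCl2(=CHPh)(PCy3)(SIMes) (cat.), CH2Cl2, 40 °C
Reagents that add atoms: none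
Why: Ring-closing metathesis starts at the monosubstituted allyl alkene and closes on the neighbouring methallyl group, both β and gauche on C3 and C8, to give cis-fused ring B with a trisubstituted C1=C10; the hindered C11=C13 and C4=C5 stay spectators.

Step 11
Reactants: 20 cis-decalin diene diol
Product: 21 1α,3α,8α,10α-tetraol
Conditions: OsO4 (cat.), NMO, acetone–H2O, 0 °C
Reagents that add atoms: N-methylmorpholine N-oxide, C[N+]1([O-])CCOCC1; water, O
Why: Catalytic syn-dihydroxylation picks C1=C10, the most electron-rich and most open alkene (C4=C5 is wedged between quaternary C3 and C6–OTBS, C11=C13 carries an allylic silyloxy group and two bulky arms), and OsO4 arrives on the convex α face that bears only the angular hydroxyls, because C4 or C7 stands axial over the β face of ring B in either chair pair, which sets O1 and O10 α.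

Step 12
Reactants: 21 tetraol
Product: 22 cis-decalin 3α,8α-diol with O1/O10 acetonide
Conditions: 2-methoxypropene, PPTS (cat.), CH2Cl2, 0 °C
Reagents that add atoms: 2-methoxypropene, C=C(C)OC
Why: Kinetic acetalisation: the secondary O1–H adds to the oxocarbenium ion and the cis-vicinal O10–H closes the dioxolane, whereas the two angular tertiary hydroxyls are too hindered to start the process at 0 °C and PPTS is too weak to ionise the tertiary allylic C3–OH.

Step 13
Reactants: 22 cis-decalin 3α,8α-diol acetonide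
Product: 24 (4Z)-cyclodecene-3,8-dione, via cyclic lead diolate 23 (not isolated)
Conditions: Pb(OAc)4, pyridine, CH2Cl2, −20 °C, short contact; filtration through neutral silica
Reagents that add atoms: none
Why: The two tertiary hydroxyls, held gauche on the α face of the cis ring junction, displace two acetates on tetravalent lead to give the five-membered diolate 23, which collapses by a concerted two-electron shift that breaks C3–C8, releases divalent lead and turns both carbinol carbons into ketones. The closest known reaction type is the Criegee cleavage of decalin-9,10-diols to cyclodecane-1,6-diones. No ring is closed by bond formation: the ten-membered ring is the perimeter of rings A and B and appears by scission (ring expansion by fragmentation), so no macrocyclisation penalty is paid. No stereocentre is made; C3 and C8 are erased, C1, C6, C7 and C10 are spectators, and C4=C5, having been a cyclohexene bond, can only emerge Z. The selectivity needed is cleavage of one glycol only, which the acetonide on O1/O10 secures, while the silyl ether on O6 stops O6 from adding to the new C3 ketone. The cis geometry built in steps 5 and 8 lets the cyclic ester form at −20 °C, and the pyridine buffer and short contact keep C7 (α to C8=O, β to O6, allylic to C11=C13) from enolising.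

Step 14
Reactants: 24 (4Z)-cyclodecene-3,8-dione
Product: 25 3β-hydroxy-8-ketone (3S)
Conditions: (R)-2-methyl-CBS-oxazaborolidine, catecholborane, toluene, −78 °C; MeOH quench, pH 7 work-up
Reagents that add atoms: none
Why: Corey–Bakshi–Shibata reduction: the (R)-oxazaborolidine binds the less hindered C3 carbonyl at the lone pair next to C2H2, treats the α-methylvinyl arm C4 as the large group and delivers hydride to the α face, giving the 3β (3S) allylic alcohol by 1,2-reduction, while the C8 ketone, flanked by branched C7 and the neopentyl-type C9, reacts more slowly at −78 °C.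

Step 15
Reactants: 25 3β-hydroxy-8-ketone; 26 isobutyryl chloride
Product: 27 3β-isobutyrate 8-ketone
Conditions: pyridine, CH2Cl2, 0 °C
Reagents that add atoms: isobutyryl chloride (26), CC(C)C(=O)Cl
Why: Acylation of the only free hydroxyl with retention at C3 under weakly basic conditions that do not enolise the C8 ketone.

Step 16
Reactants: 27 3β-isobutyrate 8-ketone
Product: 28 8β-alcohol (8R)
Conditions: (S)-2-methyl-CBS-oxazaborolidine (1 equiv), catecholborane, toluene, −40 to −20 °C; MeOH quench
Reagents that add atoms: none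
Why: Corey–Bakshi–Shibata reduction under reagent control: the (S)-oxazaborolidine binds the carbonyl lone pair on the side of the C9 methylene, branched C7 acts as the large group and hydride reaches the α face to give the 8β (8R) alcohol, while catecholborane leaves the alkenes and the ester alone.

Step 17
Reactants: 29 angelic acid
Product: 30 (Z)-2-methylbut-2-en-1-ol
Conditions: LiAlH4, Et2O, 0 °C
Reagents that add atoms: none
Why: Hydride reduction of the unsaturated acid goes 1,2 and keeps the Z geometry.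

Step 18
Reactants: 30 (Z)-2-methylbut-2-en-1-ol
Product: 31 [(2R,3S)-2,3-dimethyloxiran-2-yl]methanol
Conditions: Ti(OiPr)4 (cat.), D-(−)-diethyl tartrate (cat.), t-BuOOH, 4 Å molecular sieves, CH2Cl2, −20 °C
Reagents that add atoms: tert-butyl hydroperoxide, CC(C)(C)OO
Why: Sharpless asymmetric epoxidation: the D-(−)-tartrate ligand directs oxygen to the alkene face that gives the (2R,3S)-epoxy alcohol, syn addition keeps the C3 methyl cis to the carbinol carbon, and any minor enantiomer is removed after step 20 as a diastereomeric ester.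

Step 19
Reactants: 31 epoxy alcohol
Product: 33 (2S,3S)-2,3-dimethyloxirane-2-carboxylic acid (epoxyangelic acid), via epoxy aldehyde 32 (not isolated)
Conditions: TEMPO (cat.), PhI(OAc)2, MeCN–H2O, rt
Reagents that add atoms: water, O
Why: Oxoammonium-catalysed oxidation takes the primary alcohol through aldehyde 32 and its hydrate to the acid without opening the epoxide or touching either stereocentre; the C2 descriptor changes to S only through the priority rules.

Step 20
Reactants: 28 8β-alcohol; 33 epoxyangelic acid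
Product: 35 3β-isobutyrate 8β-epoxyangelate, via mixed anhydride 34 (not isolated)
Conditions: 33, 2,4,6-trichlorobenzoyl chloride, Et3N, toluene, rt; then 28, DMAP, rt to 40 °C
Reagents that add atoms: epoxyangelic acid (33), OC(=O)[C@@]1(C)O[C@H]1C
Why: Yamaguchi esterification: DMAP attacks the less hindered epoxyangeloyl carbonyl of 34 and the acylpyridinium acylates the hindered 8β-hydroxyl with retention at C8 and at both epoxide carbons; the preformed epoxy acid avoids angelate-to-tiglate isomerisation and a late unselective epoxidation.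

Step 21
Reactants: 35 diester acetonide
Product: 36 1α,10α-diol
Conditions: AcOH–H2O (4:1), 40 °C
Reagents that add atoms: none
Why: Acid-catalysed acetal hydrolysis, helped by release of the eclipsing strain that the dioxolane imposes on C1–C10 in the ten-membered ring; the TBDPS ether, the hindered secondary TBS ether, both esters and the electron-poor glycidic epoxide tolerate dilute acetic acid.

Step 22
Reactants: 36 1α,10α-diol
Product: 38 (1R,10R)-trans-epoxide, via C1 mesylate 37 (not isolated)
Conditions: MsCl, Et3N, CH2Cl2, 0 °C; then MeOH, K2CO3, 0 °C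
Reagents that add atoms: none
Why: Selective sulfonylation of the secondary O1–H followed by intramolecular Williamson closure (3-exo-tet SN2): the flexible ring lets O10 and the mesylate become antiperiplanar, O10 keeps the C10 configuration and inverts C1, which turns the syn-diol into the trans-epoxide faster than cold methanolic carbonate attacks the two hindered esters.

Step 23
Reactants: 38 trans-epoxide bis-silyl ether
Product: 39 6α,12-diol
Conditions: Bu4NF, AcOH, THF, 0 °C to rt
Reagents that add atoms: none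
Why: Fluoride-induced desilylation is buffered with acetic acid, so that no free alkoxide is present to trigger acyl migration from O8 to O6 or epoxide opening.

Step 24
Reactants: 39 6α,12-diol
Product: 42 CNP0117882.1, via hydroxy enal 40 (not isolated), via lactol 41 (not isolated)
Conditions: TEMPO (cat.), PhI(OAc)2, CH2Cl2, rt
Reagents that add atoms: none
Why: Oxoammonium oxidation selects the primary allylic alcohol, the 6α-hydroxyl adds to enal 40 to give the trans-fused lactol 41 and a second oxidation gives the α-methylene-γ-lactone (oxidative lactonisation of a 1,4-diol); O8 is already acylated, so only the 6,12-lactone can form and no stereocentre changes.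

Compound list

1 | (S)-carvone | CC1=CC[C@@H](CC1=O)C(C)=C | starting material
2 | (S)-10-chlorocarvone, (5S)-5-(3-chloroprop-1-en-2-yl)-2-methylcyclohex-2-en-1-one | O=C1C(C)=CC[C@H](C(=C)CCl)C1 | intermediate
3 | C12 acetate of 4 | O=C1C(C)=CC[C@H](C(=C)COC(C)=O)C1 | intermediate
4 | (S)-10-hydroxycarvone | O=C1C(C)=CC[C@H](C(=C)CO)C1 | intermediate
5 | C12 TBDPS ether of 4 | O=C1C(C)=CC[C@H](C(=C)CO[Si](c4ccccc4)(c4ccccc4)C(C)(C)C)C1 | intermediate
6 | 3-bromo-2-methylpropene | C=C(C)CBr | starting material
7 | lithium C3,C8-enolate of 5 | [Li+].[O-]C1=C[C@@H](C(=C)CO[Si](c4ccccc4)(c4ccccc4)C(C)(C)C)CC=C1C | intermediate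
8 | 8α-methallyl enone (H8 β, side chain β) | O=C1C(C)=CC[C@H](C(=C)CO[Si](c4ccccc4)(c4ccccc4)C(C)(C)C)[C@H]1CC(C)=C | intermediate
9 | lithium C3,C8-enolate of 8 | [Li+].[O-]C1=C(CC(C)=C)[C@@H](C(=C)CO[Si](c4ccccc4)(c4ccccc4)C(C)(C)C)CC=C1C | intermediate
10 | lithium 8α-alkoxide, 8β-methallyl enone | O=C1C(C)=CC[C@H](C(=C)CO[Si](c4ccccc4)(c4ccccc4)C(C)(C)C)[C@]1([O-])CC(C)=C.[Li+] | intermediate
11 | 8α-trimethylsilyloxy-8β-methallyl enone | O=C1C(C)=CC[C@H](C(=C)CO[Si](c4ccccc4)(c4ccccc4)C(C)(C)C)[C@]1(O[Si](C)(C)C)CC(C)=C | intermediate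
12 | potassium linear dienolate of 11 (C3=C4, C5=C6) | [K+].[O-]C1=C(C)C=C[C@H](C(=C)CO[Si](c4ccccc4)(c4ccccc4)C(C)(C)C)[C@]1(O[Si](C)(C)C)CC(C)=C | intermediate
13 | dienyl triflate | O=S(=O)(OC1=C(C)C=C[C@H](C(=C)CO[Si](c4ccccc4)(c4ccccc4)C(C)(C)C)[C@]1(O[Si](C)(C)C)CC(C)=C)C(F)(F)F | intermediate
14 | allyltributylstannane | C=CC[Sn](CCCC)(CCCC)CCCC | starting material
15 | 3-allyl cyclohexa-1,3-diene | C=CCC1=C(C)C=C[C@H](C(=C)CO[Si](c4ccccc4)(c4ccccc4)C(C)(C)C)[C@]1(O[Si](C)(C)C)CC(C)=C | intermediate
16 | 3α,6α-endoperoxide (2,3-dioxabicyclo[2.2.2]oct-5-ene) | C=CC[C@]12OO[C@H](C=C1C)[C@H](C(=C)CO[Si](c4ccccc4)(c4ccccc4)C(C)(C)C)[C@]2(O[Si](C)(C)C)CC(C)=C | intermediate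
17 | 3α,6α-diol, 8α-trimethylsilyl ether | O[C@@]1(CC=C)C(C)=C[C@@H](O)[C@H](C(=C)CO[Si](c4ccccc4)(c4ccccc4)C(C)(C)C)[C@]1(O[Si](C)(C)C)CC(C)=C | intermediate
18 | 3α,6α,8α-triol (3β-allyl, 8β-methallyl) | O[C@@]1(CC=C)C(C)=C[C@@H](O)[C@H](C(=C)CO[Si](c4ccccc4)(c4ccccc4)C(C)(C)C)[C@]1(O)CC(C)=C | intermediate
19 | 6-O-TBS ether of 18 | O[C@@]1(CC=C)C(C)=C[C@@H](O[Si](C)(C)C(C)(C)C)[C@H](C(=C)CO[Si](c4ccccc4)(c4ccccc4)C(C)(C)C)[C@]1(O)CC(C)=C | intermediate
20 | cis-decalin 3α,8α-diol, C1=C10 and C4=C5 | O[C@@]12C(C)=C[C@@H](O[Si](C)(C)C(C)(C)C)[C@H](C(=C)CO[Si](c4ccccc4)(c4ccccc4)C(C)(C)C)[C@]1(O)CC(C)=CC2 | intermediate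
21 | cis-decalin 1α,3α,8α,10α-tetraol | O[C@@]12C(C)=C[C@@H](O[Si](C)(C)C(C)(C)C)[C@H](C(=C)CO[Si](c4ccccc4)(c4ccccc4)C(C)(C)C)[C@]1(O)C[C@@](C)(O)[C@@H](O)C2 | intermediate
22 | cis-decalin 3α,8α-diol, O1/O10 acetonide (key-step precursor) | O[C@@]12C(C)=C[C@@H](O[Si](C)(C)C(C)(C)C)[C@H](C(=C)CO[Si](c4ccccc4)(c4ccccc4)C(C)(C)C)[C@]1(O)C[C@@]1(C)OC(C)(C)O[C@H]1C2 | intermediate
23 | cyclic O3,O8 lead diolate diacetate | CC(=O)O[Pb]3(OC(C)=O)O[C@@]12C(C)=C[C@@H](O[Si](C)(C)C(C)(C)C)[C@H](C(=C)CO[Si](c4ccccc4)(c4ccccc4)C(C)(C)C)[C@]1(O3)C[C@@]1(C)OC(C)(C)O[C@H]1C2 | intermediate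
24 | (4Z)-cyclodecene-3,8-dione (key-step product) | O=C1/C(C)=C\[C@@H](O[Si](C)(C)C(C)(C)C)[C@H](C(=C)CO[Si](c4ccccc4)(c4ccccc4)C(C)(C)C)C(=O)C[C@@]2(C)OC(C)(C)O[C@H]2C1 | intermediate
25 | 3β-hydroxy-8-ketone (3S) | O[C@@H]1/C(C)=C\[C@@H](O[Si](C)(C)C(C)(C)C)[C@H](C(=C)CO[Si](c4ccccc4)(c4ccccc4)C(C)(C)C)C(=O)C[C@@]2(C)OC(C)(C)O[C@H]2C1 | intermediate
26 | isobutyryl chloride | CC(C)C(=O)Cl | starting material
27 | 3β-isobutyrate 8-ketone | CC(C)C(=O)O[C@@H]1/C(C)=C\[C@@H](O[Si](C)(C)C(C)(C)C)[C@H](C(=C)CO[Si](c4ccccc4)(c4ccccc4)C(C)(C)C)C(=O)C[C@@]2(C)OC(C)(C)O[C@H]2C1 | intermediate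
28 | 3β-isobutyrate 8β-alcohol (8R) | CC(C)C(=O)O[C@@H]1/C(C)=C\[C@@H](O[Si](C)(C)C(C)(C)C)[C@H](C(=C)CO[Si](c4ccccc4)(c4ccccc4)C(C)(C)C)[C@H](O)C[C@@]2(C)OC(C)(C)O[C@H]2C1 | intermediate
29 | angelic acid | C/C=C(/C)C(=O)O | starting material
30 | (Z)-2-methylbut-2-en-1-ol | C/C=C(/C)CO | intermediate
31 | [(2R,3S)-2,3-dimethyloxiran-2-yl]methanol | OC[C@@]1(C)O[C@H]1C | intermediate
32 | (2S,3S)-2,3-dimethyloxirane-2-carbaldehyde | O=C[C@@]1(C)O[C@H]1C | intermediate
33 | (2S,3S)-2,3-dimethyloxirane-2-carboxylic acid | OC(=O)[C@@]1(C)O[C@H]1C | intermediate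
34 | epoxyangelic 2,4,6-trichlorobenzoic anhydride | O=C(OC(=O)[C@@]1(C)O[C@H]1C)c2c(Cl)cc(Cl)cc2Cl | intermediate
35 | 3β-isobutyrate 8β-epoxyangelate, acetonide, bis-silyl ether | CC(C)C(=O)O[C@@H]1/C(C)=C\[C@@H](O[Si](C)(C)C(C)(C)C)[C@H](C(=C)CO[Si](c4ccccc4)(c4ccccc4)C(C)(C)C)[C@H](OC(=O)[C@@]3(C)O[C@H]3C)C[C@@]2(C)OC(C)(C)O[C@H]2C1 | intermediate
36 | 1α,10α-diol | CC(C)C(=O)O[C@@H]1/C(C)=C\[C@@H](O[Si](C)(C)C(C)(C)C)[C@H](C(=C)CO[Si](c4ccccc4)(c4ccccc4)C(C)(C)C)[C@H](OC(=O)[C@@]3(C)O[C@H]3C)C[C@@](C)(O)[C@@H](O)C1 | intermediate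
37 | 1α-mesylate 10α-alcohol | CC(C)C(=O)O[C@@H]1/C(C)=C\[C@@H](O[Si](C)(C)C(C)(C)C)[C@H](C(=C)CO[Si](c4ccccc4)(c4ccccc4)C(C)(C)C)[C@H](OC(=O)[C@@]3(C)O[C@H]3C)C[C@@](C)(O)[C@@H](OS(C)(=O)=O)C1 | intermediate
38 | (1R,10R)-trans-epoxide, bis-silyl ether | CC(C)C(=O)O[C@@H]1/C(C)=C\[C@@H](O[Si](C)(C)C(C)(C)C)[C@H](C(=C)CO[Si](c4ccccc4)(c4ccccc4)C(C)(C)C)[C@H](OC(=O)[C@@]3(C)O[C@H]3C)C[C@@]2(C)O[C@@H]2C1 | intermediate
39 | 6α,12-diol | CC(C)C(=O)O[C@@H]1/C(C)=C\[C@@H](O)[C@H](C(=C)CO)[C@H](OC(=O)[C@@]3(C)O[C@H]3C)C[C@@]2(C)O[C@@H]2C1 | intermediate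
40 | 6α-hydroxy C12 enal | CC(C)C(=O)O[C@@H]1/C(C)=C\[C@@H](O)[C@H](C(=C)C=O)[C@H](OC(=O)[C@@]3(C)O[C@H]3C)C[C@@]2(C)O[C@@H]2C1 | intermediate
41 | trans-fused 6,12-lactol (C12 epimers) | CC(C)C(=O)O[C@@H]1/C(C)=C\[C@H]4OC(O)C(=C)[C@@H]4[C@H](OC(=O)[C@@]3(C)O[C@H]3C)C[C@@]2(C)O[C@@H]2C1 | intermediate
42 | CNP0117882.1, (1R,3S,6R,7R,8R,10R) with (2S,3S)-epoxyangelate | C=C1C(=O)O[C@@H]2/C=C(/C)[C@@H](OC(=O)C(C)C)C[C@H]3O[C@]3(C)C[C@@H](OC(=O)[C@@]3(C)O[C@H]3C)[C@@H]12 | target

Total step count: 24. Longest linear sequence: 21 steps from (S)-carvone (steps 1–16 and 20–24). Acid 33 is made in three steps (17–19) on the side.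

Steps most likely to fail

Step 16. Hydride transfer to the hindered C8 carbonyl may be sluggish. The conformational bias of the ten-membered ring may also erode reagent control, so that facial selectivity is poor. The fallback sets out from 27 and gives up control at the reduction stage. Reduction with NaBH4 in MeOH–CH2Cl2 at −40 °C gives both carbinols, which are separated; the 8β-alcohol is 28 itself. The 8α-alcohol F1 is esterified with acid 33 under Mitsunobu conditions (PPh3, diisopropyl azodicarboxylate, toluene, 0 °C to rt). This goes by SN2 inversion at C8. Both epimers therefore come back to the route at 35.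

Step 11. Osmylation of C11=C13 may compete with that of C1=C10 (loss of chemoselectivity, over-oxidation). The fallback sets out from 20 and replaces osmium by an electrophile that is known to prefer the trisubstituted ring alkene of limonene-type dienes. One equivalent of mCPBA with NaHCO3 in CH2Cl2 at −20 °C, guided by the angular hydroxyls and the convex face, gives the 1α,10α-epoxide F2. Bromide-catalysed insertion of CO2 (Bu4NBr, CO2 under pressure, 80 °C) opens C1 with inversion and recloses with a second inversion. This gives the cis-fused 1α,10α-carbonate F3 with net retention. Methanolysis (K2CO3, MeOH) comes back to the route at 21.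

Step 14. The two carbonyl groups may not be told apart well enough, so that C8 is reduced by the catalyst antipode that suits only C3. The fallback sets out from 24 and moves the differentiation from the reduction to an oxidation.
- Both ketones are reduced with the (S)-oxazaborolidine and excess catecholborane, the antipode that C8 needs, to give the 3α,8β-diol F4.
- Activated MnO2 in CH2Cl2 re-oxidises only the allylic C3 carbinol to the 8β-hydroxy enone F5.
- Yamaguchi esterification with 33 gives the 8β-epoxyangelate enone F6.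
- The enone is now the only carbonyl, and the (R)-oxazaborolidine with catecholborane gives the 3β-alcohol F7.
- Isobutyryl chloride in pyridine comes back to the route at 35.

Further compounds

F1 | step 16 | 3β-isobutyrate 8α-alcohol (8-epimer of 28) | CC(C)C(=O)O[C@@H]1/C(C)=C\[C@@H](O[Si](C)(C)C(C)(C)C)[C@H](C(=C)CO[Si](c4ccccc4)(c4ccccc4)C(C)(C)C)[C@@H](O)C[C@@]2(C)OC(C)(C)O[C@H]2C1
F2 | step 11 | cis-decalin 3α,8α-diol 1α,10α-epoxide | O[C@@]12C(C)=C[C@@H](O[Si](C)(C)C(C)(C)C)[C@H](C(=C)CO[Si](c4ccccc4)(c4ccccc4)C(C)(C)C)[C@]1(O)C[C@@]3(C)O[C@H]3C2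
F3 | step 11 | cis-decalin 3α,8α-diol 1α,10α-cyclic carbonate | O[C@@]12C(C)=C[C@@H](O[Si](C)(C)C(C)(C)C)[C@H](C(=C)CO[Si](c4ccccc4)(c4ccccc4)C(C)(C)C)[C@]1(O)C[C@@]3(C)OC(=O)O[C@H]3C2
F4 | step 14 | 3α,8β-diol | O[C@H]1/C(C)=C\[C@@H](O[Si](C)(C)C(C)(C)C)[C@H](C(=C)CO[Si](c4ccccc4)(c4ccccc4)C(C)(C)C)[C@H](O)C[C@@]2(C)OC(C)(C)O[C@H]2C1
F5 | step 14 | 8β-hydroxy 3-enone | O=C1/C(C)=C\[C@@H](O[Si](C)(C)C(C)(C)C)[C@H](C(=C)CO[Si](c4ccccc4)(c4ccccc4)C(C)(C)C)[C@H](O)C[C@@]2(C)OC(C)(C)O[C@H]2C1
F6 | step 14 | 8β-epoxyangelate 3-enone | O=C1/C(C)=C\[C@@H](O[Si](C)(C)C(C)(C)C)[C@H](C(=C)CO[Si](c4ccccc4)(c4ccccc4)C(C)(C)C)[C@H](OC(=O)[C@@]3(C)O[C@H]3C)C[C@@]2(C)OC(C)(C)O[C@H]2C1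
F7 | step 14 | 8β-epoxyangelate 3β-alcohol | O[C@@H]1/C(C)=C\[C@@H](O[Si](C)(C)C(C)(C)C)[C@H](C(=C)CO[Si](c4ccccc4)(c4ccccc4)C(C)(C)C)[C@H](OC(=O)[C@@]3(C)O[C@H]3C)C[C@@]2(C)OC(C)(C)O[C@H]2C1
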